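Electrophile is left over in the teal run: it still reads 13.9% at 1.00 min, although that flask got 1.68 nucleophile per electrophile charged. Theta and eta share one recipe and differ in when they stop.

| flask | electrophile | nucleophile | remark | time |
|---|---|---|---|---|
| teal | 0.50 mM | 0.84 mM | run made earlier |  |
| red | 0.50 mM | 1.3 mM | run made earlier |  |
| blue | 0.75 mM | 0.60 mM | run made earlier |  |
| theta | 0.50 mM | 0.600 mM |  | 0.80 min |
| eta | 0.50 mM | 0.600 mM |  | 2.5 min |

| run | time / min | product / % | electrophile / % |
|---|---|---|---|
| teal | 0.167 | 77.8 | 21.9 |
| teal | 0.417 | 81.7 | 15.9 |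
| teal | 0.667 | 84.5 | 14.3 |
| teal | 1.00 | 86.6 | 13.9 |
| teal | 1.50 | 87.3 | 12.6 |
| teal | 2.00 | 91.6 | 11.0 |
| teal | 2.50 | 90.1 | 8.7 |
| red | 0.200 | 97.9 | 2.1 |
| red | 0.333 | 99.4 | 0 |
| red | 0.500 | 100.9 | 0 |
| red | 0.667 | 98.4 | 0 |
| red | 1.00 | 100.4 | 0 |
| red | 1.50 | 100.2 | 0 |
| red | 2.50 | 100.2 | 0 |
| blue | 0.200 | 40.8 | 59.1 |
| blue | 0.667 | 44.4 | 53.3 |
| blue | 1.33 | 51.3 | 48.8 |
| blue | 2.00 | 55.1 | 42.8 |
| blue | 2.50 | 57.9 | 40.7 |

(each reading ± 1 percentage point)



- the flask that ends with the higher amount of product, in percent of the electrophile charged, or "neither" when 2 percentage points or less lies between them (theta / eta / neither)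
- final product, as a percentage of the electrophile charged, in theta
- final product, as a percentage of the electrophile charged, in eta

An excess of nucleophile and a stalled electrophile don't go together if one nucleophile serves one electrophile, but they do if two are used up per product, which makes the nucleophile the limiting reagent of the fast start. Teal then allows 84.0%, and its electrophile reads 15.9% at 0.417 min. Blue allows 40.0%, and its product reads 40.8% at 0.200 min. For theta and eta, the nucleophile charged over twice the electrophile charged, the burst share, is 60.0%.

The electrophile left in teal and blue creeps on. Blue has the same nucleophile charge as theta and eta but more electrophile, so borrowing its rate is my assumption: I read its decay from 59.1% to 40.7% as first order, 0.162 min⁻¹, a reading that carries their scatter. Applied to what the burst leaves, this gives me 64.9% in theta and 73.3% in eta, a gap of 8.4 percentage points, wider than the margin, so I expect eta to end higher.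

The forecast also picks eta, with 65% and 74%, from “The burst product is about half the nucleophile charged”, its eta lying 0.70 points above mine.

The flasks give 64.6% in theta and 74.5% in eta, so eta ends higher.

    electrophile + nucleophile → acid set free + product (k = 1310 L mol⁻¹ s⁻¹)
    nucleophile + acid set free ⇌ protonated nucleophile, settled at all times (K = 8.94 × 10⁶ L mol⁻¹)
    nucleophile ⇌ dormant form (K = 0.887, k = 1.29 s⁻¹)
    crystals ⇌ acid set free, rate k4*(cs4 - [acid set free]) while solid is left; crystals form when [acid set free] > cs4 (solubility = 0.0110 mM, k = 6.04 s⁻¹)

In theta, half of the product-forming turnover up to 0.80 min is done by 1.19 s, far sooner than that time, and 95% of it by 0.400 min. At 0.800 min, 0.45% of theta's nucleophile is free, against 45.3% held as protonated nucleophile.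

For a neighbour like theta with 0.85 mM electrophile, I reckon a burst share of 35.3%, and the same borrowed creep takes my estimate to 43.2% at 0.800 min. That neighbour flask gives 43.5%.

The earlier runs and the new flask were computed for substances that don't exist; the scatter is artificial.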